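**Retrosynthetic overview**
1. Komaroviquinone ⇐ oxidative demethylation of a 10β‑hydroxy‑7‑oxo‑11,12,14‑trimethoxy‑icetexane; the 10‑OH then closes onto C7 to give the oxa‑bridge (last ring formed).
2. C7 ketone ⇐ benzylic oxidation of the 10β‑hydroxy‑icetexane.
3. Seven‑membered ring B, the C9–C20 bond and the C10–O bond ⇐ one cationic [1,2]‑aryl shift (Wagner–Meerwein) of a 20‑mesyloxy‑abietane, with water capturing C10 anti to the migrating arene.
4. Trimethoxy‑abietan‑20‑ol ⇐ ester reduction ⇐ reductive methylation ⇐ Teuber oxidation ⇐ selective O‑methylation of (+)‑carnosic acid.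
5. Ring order: rings A and C and the C5 stereocentre are bought in carnosic acid; ring B by ring expansion (step 5); oxa‑bridge in step 7.

Assumptions: (+)‑carnosic acid (bulk rosemary extract) is taken as the cheap chiral starting material. Abietane numbering (C1–C20) is used throughout. Only reagents whose carbons enter the skeleton (MeI, Me2SO4) are numbered; other reagents are given with SMILES in each step.

**Step 1**
Reactants: 1 (+)‑carnosic acid [(5S,10R)‑11,12‑dihydroxyabieta‑8,11,13‑trien‑20‑oic acid]; 2 iodomethane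
Product: 3 methyl 12‑O‑methylcarnosate [methyl (5S,10R)‑11‑hydroxy‑12‑methoxyabieta‑8,11,13‑trien‑20‑oate]
Conditions: MeI (2.2 equiv), K2CO3, degassed acetone, rt, Ar
Reagents that add atoms: iodomethane, CI (two CH3)
Why: O‑alkylation (esterification plus Williamson) of the carboxylate and the exposed C12 phenoxide; O11 is shielded by C1‑H2/C20 and hydrogen‑bonded to the C20 carbonyl, so it stays free, and no stereocentre is touched.

**Step 2**
Reactants: 3
Product: 4 methyl (5S,10R)‑12‑methoxy‑11,14‑dioxoabieta‑8,12‑dien‑20‑oate (para‑quinone)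
Conditions: Fremy's salt (3 equiv), aq. KH2PO4, acetone/H2O, rt
Reagents that add atoms: potassium nitrosodisulfonate, [K+].[K+].[O-]S(=O)(=O)N([O])S(=O)(=O)[O-] (O at C14)
Why: Teuber oxidation; the 11‑phenol has a free para position (C14), so it gives the para‑quinone with the 12‑OMe retained.

**Step 3**
Reactants: 4; 5 dimethyl sulfate
Product: 6 methyl (5S,10R)‑11,12,14‑trimethoxyabieta‑8,11,13‑trien‑20‑oate
Conditions: Na2S2O4, n‑Bu4NBr, THF/H2O, rt; then aq. KOH, Me2SO4, rt (one pot, Ar)
Reagents that add atoms: dimethyl sulfate, COS(=O)(=O)OC (two CH3)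
Why: Reductive methylation; dithionite gives the hydroquinone, which is O‑methylated in situ under phase transfer, while the hindered C20 ester on quaternary C10 is not saponified.

**Step 4**
Reactants: 6
Product: 7 (5S,10R)‑11,12,14‑trimethoxyabieta‑8,11,13‑trien‑20‑ol
Conditions: LiAlH4, THF, reflux
Reagents that add atoms: none
Why: Hydride reduction of the hindered ester to the neopentyl primary alcohol; aryl methyl ethers and both stereocentres are inert.

**Step 5**
Reactants: 7
Product: 8 (5S,10S)‑11,12,14‑trimethoxy‑9(10→20)‑abeo‑abieta‑8,11,13‑trien‑10β‑ol (6‑7‑6 icetexane; 10‑OH trans to H‑5)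
Conditions: MsCl, Et3N, CH2Cl2, 0 °C; then acetone/H2O (1:1), NaHCO3, 60 °C (crude mesylate carried through)
Reagents that add atoms: water, O (the 10‑OH); MsCl, CS(=O)(=O)Cl, is used but leaves no atoms in 8
Why: Neophyl‑type Wagner–Meerwein rearrangement, a suprafacial cationic [1,2]‑sigmatropic aryl shift: the electron‑rich arene migrates from C10 to C20 through a phenonium ion, forming C9–C20 and the seven‑membered ring, and water opens the bridged ion at tertiary C10 anti to the departing aryl, which sets 10β‑OH (10S) while C5 is untouched.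

**Step 6**
Reactants: 8
Product: 9 (5S,10S)‑10β‑hydroxy‑11,12,14‑trimethoxy‑9(10→20)‑abeo‑abieta‑8,11,13‑trien‑7‑one (may equilibrate with its 7,10‑bridged hemiketal)
Conditions: PDC, t‑BuOOH, Celite, benzene, rt
Reagents that add atoms: tert‑butyl hydroperoxide, CC(C)(C)OO (the C7 oxygen)
Why: Radical benzylic oxidation (Cr(VI)/t‑BuOOH) at C7, the benzylic CH2 para to 12‑OMe; C20 is neopentylic and inductively deactivated by the adjacent C10–OH, the isopropyl methine lies in the arene plane, and the tertiary alcohol cannot be oxidised.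

**Step 7**
Reactants: 9
Product: 10 komaroviquinone (5S,7S,10S)
Conditions: CAN (3 equiv), MeCN/H2O (2:1), 0 °C
Reagents that add atoms: water, O (quinone oxygens; the 11‑ and 14‑OMe leave as MeOH)
Why: CAN oxidative demethylation of the para‑related 11/14‑dimethoxy pair gives the 12‑methoxy‑1,4‑quinone, and the 10β‑OH then adds to the quinone‑activated C7 ketone; the 8‑oxabicyclo[3.2.1]octane bridge from C10 allows only the 7S hemiketal.

**Compound list**
1 | (+)‑carnosic acid | CC(C)c1cc2CC[C@H]3C(C)(C)CCC[C@]3(C(=O)O)c2c(O)c1O | starting material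
2 | iodomethane | CI | starting material
3 | methyl 12‑O‑methylcarnosate | CC(C)c1cc2CC[C@H]3C(C)(C)CCC[C@]3(C(=O)OC)c2c(O)c1OC | intermediate
4 | methyl 12‑methoxy‑11,14‑dioxoabieta‑8,12‑dien‑20‑oate | CC(C)C1=C(OC)C(=O)C2=C(C1=O)CC[C@H]1C(C)(C)CCC[C@]21C(=O)OC | intermediate
5 | dimethyl sulfate | COS(=O)(=O)OC | starting material
6 | methyl 11,12,14‑trimethoxyabieta‑8,11,13‑trien‑20‑oate | CC(C)c1c(OC)c2CC[C@H]3C(C)(C)CCC[C@]3(C(=O)OC)c2c(OC)c1OC | intermediate
7 | 11,12,14‑trimethoxyabieta‑8,11,13‑trien‑20‑ol | CC(C)c1c(OC)c2CC[C@H]3C(C)(C)CCC[C@]3(CO)c2c(OC)c1OC | intermediate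
8 | 11,12,14‑trimethoxy‑icetexa‑8,11,13‑trien‑10β‑ol | CC(C)c1c(OC)c2CC[C@H]3C(C)(C)CCC[C@]3(O)Cc2c(OC)c1OC | intermediate
9 | 10β‑hydroxy‑11,12,14‑trimethoxy‑icetexa‑8,11,13‑trien‑7‑one | CC(C)c1c(OC)c2C(=O)C[C@H]3C(C)(C)CCC[C@]3(O)Cc2c(OC)c1OC | intermediate
10 | komaroviquinone | COC1=C(C(C)C)C(=O)C2=C(C[C@@]34CCCC(C)(C)[C@@H]3C[C@]2(O)O4)C1=O | target

**Totals**
Total steps: 7. Longest linear sequence: 7 (fully linear from carnosic acid).

**Three steps most likely to fail, with fallbacks**
1. Step 5 (aryl shift with water capture). E1 loss to the Δ1(10)/Δ5(10) olefins or imperfect facial control may compete. Fallback: separate the two events. Run the shift under non‑nucleophilic conditions (Tf2O, hindered pyridine) to make the olefin deliberately, then install the 10β‑oxygen by epoxidation and LiAlH4 opening, or by Mukaiyama hydration.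
2. Step 6 (C7 benzylic oxidation). C7/C20 site selectivity, arene over‑oxidation, or trapping of a C7 cation by the 10‑OH as the 7,10‑ether are the risks. Fallback: oxidise C7 at the abietane stage on ester 6, where it is the only benzylic CH2 (CrO3/AcOH). Reduce the ketone (NaBH4), protect the 7‑OH as its TBS ether, carry it through steps 4–5, then desilylate and oxidise the alcohol (Dess–Martin). This costs about four extra steps but removes the selectivity problem.
3. Step 1 (mono‑methylation at O12 in the presence of O11). Over‑ or mis‑methylation is possible. Fallback: tie O11 to C20 as the 11,20‑γ‑lactone (DCC), methylate O12, open with LiAlH4 to the 11,20‑diol, then do the Teuber oxidation and a phenol‑selective reductive methylation (K2CO3/MeI) to converge on 7.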